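**Retrosynthetic overview**

1. Numbering (3,7-dioxabicyclo[3.3.0]octane): C1 = bridgehead carbinol, C2(Ar), O3, C4, C5 = bridgehead CH, C6(Ar), O7, C8; ring A = C1–C2–O3–C4–C5, ring B = C5–C6–O7–C8–C1; Ar = 3,4-dimethoxyphenyl, exo at C2 and endo at C6.
2. Feature used: the tertiary carbinol C1 sits in an erythro 1-arylglycerol, O3–C2(Ar)–C1(OH)–C8–O7, which is the anti adduct of an aryl Grignard reagent with (S)-glyceraldehyde acetonide. Only the C1–C5 bond is missing, so the C1–H bond of the chiral pool is turned into it.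
3. Key disconnection C1–C5: a diazoacetate on O3 gives, with Rh2(NHCOCH3)4, a carbene that inserts into the dioxolane C1–H bond with retention and closes ring A as a γ-lactone (C4 = carbonyl).
4. Ring B: C5–C6 by Claisen acylation of the lactone alkoxide-enolate dianion with methyl 3,4-dimethoxybenzoate; C6–O7 by hemiketalisation once O7 is unmasked; C6–H by hydride delivery to the oxocarbenium ion from the convex face (aryl endo).
5. Ring order: ring A as lactone (step 4), ring B (steps 8 and 9), then reduction of the C4 carbonyl to the methylene ether (steps 10 and 11).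

Key step: step 4

Assumption: (S)-glyceraldehyde acetonide is bought and distilled just before use, because it oligomerises and loses optical purity on storage.

**Route**

Step 1
Reactants: 1 (S)-glyceraldehyde acetonide; 2 4-bromoveratrole
Product: 4 (R)-(3,4-dimethoxyphenyl)[(S)-2,2-dimethyl-1,3-dioxolan-4-yl]methanol (anti adduct), via 3,4-dimethoxyphenylmagnesium bromide 3 (not isolated)
Conditions: Mg, THF, rt; then 1, THF, −78 °C; sat. aq. NH4Cl
Reagents that add atoms: none
Why: Grignard addition under Felkin–Anh (non-chelation) control, in which the α dioxolane oxygen lies anti to the incoming aryl group, so the C2 carbinol should form mainly as the anti (erythro, 2R) isomer, the minor syn epimer being removed by chromatography.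

Step 2
Reactants: 4 (R)-(3,4-dimethoxyphenyl)[(S)-2,2-dimethyl-1,3-dioxolan-4-yl]methanol
Product: 5 (R)-(3,4-dimethoxyphenyl)[(S)-2,2-dimethyl-1,3-dioxolan-4-yl]methyl bromoacetate
Conditions: BrCH2COBr, NaHCO3, MeCN, 0 °C
Reagents that add atoms: bromoacetyl bromide, O=C(Br)CBr
Why: O-acylation of the secondary benzylic alcohol by an acyl bromide, with NaHCO3 taking up HBr so that the acetonide survives and no stereocentre is touched.

Step 3
Reactants: 5 (R)-(3,4-dimethoxyphenyl)[(S)-2,2-dimethyl-1,3-dioxolan-4-yl]methyl bromoacetate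
Product: 6 (R)-(3,4-dimethoxyphenyl)[(S)-2,2-dimethyl-1,3-dioxolan-4-yl]methyl diazoacetate
Conditions: TsNHNHTs, DBU, THF, 0 °C
Reagents that add atoms: N,N'-ditosylhydrazine, Cc1ccc(cc1)S(=O)(=O)NNS(=O)(=O)c1ccc(C)cc1
Why: diazoacetate synthesis from a bromoacetate (N-alkylation of the ditosylhydrazine anion, then base-induced loss of two sulfinates), which should work under mild base that leaves the acetonide and both stereocentres alone.

Step 4
Reactants: 6 (R)-(3,4-dimethoxyphenyl)[(S)-2,2-dimethyl-1,3-dioxolan-4-yl]methyl diazoacetate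
Product: 7 (5S,6R)-6-(3,4-dimethoxyphenyl)-2,2-dimethyl-1,3,7-trioxaspiro[4.4]nonan-8-one
Conditions: Rh2(NHCOCH3)4 (1 mol %), CH2Cl2, reflux, 6 added over 6 h by syringe pump
Reagents that add atoms: none
Why: The divalent rhodium acetamidate should expel N2 from 6 to give an electrophilic dirhodium carbene at C5, which inserts into the C1–H bond through a concerted three-centre transition state with hydride-transfer character; the closest known reaction type is the dirhodium carboxamidate-catalysed 1,5 C–H insertion of diazoacetates into C–H bonds next to an ether oxygen, which gives γ-lactones. Ring A closes as a five-membered lactone by 1,5-insertion (C5–C4–O3–C2 onto C1), the preferred mode for an ester-tethered carbene. C1 becomes the quaternary carbinol centre with retention, because the C1–C5 bond forms on the face that carried hydrogen, so its configuration comes directly from (S)-glyceraldehyde, while C2 is a spectator. The step needs site selectivity for C1–H over the C8 methylene (six-membered lactone), the benzylic C2–H (four-membered lactone), addition to the electron-rich arene and oxonium ylide formation at the dioxolane oxygens. The tertiary, oxygen-activated C1–H in a five-ring transition state and the electron-donating acetamidate ligands, which temper the carbene and favour insertion over aromatic addition, should secure it, and slow addition of 6 suppresses carbene dimerisation.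

Step 5
Reactants: 7 (5S,6R)-6-(3,4-dimethoxyphenyl)-2,2-dimethyl-1,3,7-trioxaspiro[4.4]nonan-8-one
Product: 8 (4S,5R)-5-(3,4-dimethoxyphenyl)-4-hydroxy-4-(hydroxymethyl)oxolan-2-one
Conditions: AcOH/H2O (4:1), 40 °C
Reagents that add atoms: none
Why: acid-catalysed acetal hydrolysis under conditions too mild to ionise the benzylic lactone C2–O3 bond; the diol is carried on at once so that the free primary hydroxyl has no time to translactonise.

Step 6
Reactants: 8 (4S,5R)-5-(3,4-dimethoxyphenyl)-4-hydroxy-4-(hydroxymethyl)oxolan-2-one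
Product: 9 (4S,5R)-4-[(tert-butyldimethylsilyloxy)methyl]-5-(3,4-dimethoxyphenyl)-4-hydroxyoxolan-2-one
Conditions: TBSCl, imidazole, DMF, 0 °C
Reagents that add atoms: tert-butyldimethylsilyl chloride, CC(C)(C)[Si](C)(C)Cl
Why: selective silylation of the primary O7 hydroxyl (the tertiary C1 hydroxyl is too hindered), which masks O7 and leaves C1–OH free to become the alkoxide of the dianion.

Step 7
Reactants: 9 (4S,5R)-4-[(tert-butyldimethylsilyloxy)methyl]-5-(3,4-dimethoxyphenyl)-4-hydroxyoxolan-2-one; 10 methyl 3,4-dimethoxybenzoate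
Product: 12 (3RS,4S,5R)-4-[(tert-butyldimethylsilyloxy)methyl]-3-(3,4-dimethoxybenzoyl)-5-(3,4-dimethoxyphenyl)-4-hydroxyoxolan-2-one, via dilithium alkoxide-enolate 11 (not isolated)
Conditions: i-Pr2NLi (3.2 equiv), THF, −78 °C; then 10, −78 to −20 °C; sat. aq. NH4Cl at −78 °C
Reagents that add atoms: none
Why: Fráter–Seebach-type dianion formation followed by crossed Claisen acylation, in which the C1 alkoxide blocks β-elimination from the C5 enolate and the third equivalent of base holds the product as its stabilised enolate; C5 is epimerisable here and is fixed later by the cis ring fusion.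

Step 8
Reactants: 12 (3RS,4S,5R)-4-[(tert-butyldimethylsilyloxy)methyl]-3-(3,4-dimethoxybenzoyl)-5-(3,4-dimethoxyphenyl)-4-hydroxyoxolan-2-one
Product: 14 (1S,2R,5S)-2,6-bis(3,4-dimethoxyphenyl)-1,6-dihydroxy-3,7-dioxabicyclo[3.3.0]octan-4-one (C6 anomers), via desilylated hydroxy ketone 13 (not isolated)
Conditions: HF·pyridine, pyridine, THF, 0 °C to rt
Reagents that add atoms: none
Why: fluoride desilylation under non-basic conditions frees the O7 hydroxyl, which adds to the C6 ketone (5-exo-trig hemiketalisation) from the C5 epimer whose aroyl group is cis to C8, the other epimer feeding in through the enol, so the cis-fused bicycle sets C5.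

Step 9
Reactants: 14 (1S,2R,5S)-2,6-bis(3,4-dimethoxyphenyl)-1,6-dihydroxy-3,7-dioxabicyclo[3.3.0]octan-4-one
Product: 15 (1S,2R,5R,6R)-2,6-bis(3,4-dimethoxyphenyl)-1-hydroxy-3,7-dioxabicyclo[3.3.0]octan-4-one
Conditions: Et3SiH (excess, added first), BF3·OEt2, CH2Cl2, −78 to −30 °C
Reagents that add atoms: none
Why: ionic hydrogenation of a cyclic hemiketal, in which BF3·OEt2 gives the aryl-stabilised C6 oxocarbenium ion and Et3SiH delivers hydride to the convex (exo) face of the cis-fused bicycle, so the C6 aryl group should end up endo (6R); the low temperature keeps the benzylic lactone C2–O3 bond intact.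

Step 10
Reactants: 15 (1S,2R,5R,6R)-2,6-bis(3,4-dimethoxyphenyl)-1-hydroxy-3,7-dioxabicyclo[3.3.0]octan-4-one
Product: 16 (1S,2R,5R,6R)-2,6-bis(3,4-dimethoxyphenyl)-3,7-dioxabicyclo[3.3.0]octane-1,4-diol (C4 anomers)
Conditions: i-Bu2AlH (2.5 equiv), CH2Cl2, −78 °C; aq. KNaC4H4O6 (potassium sodium tartrate)
Reagents that add atoms: none
Why: partial reduction of a γ-lactone to the lactol, possible because the tetrahedral aluminium hemiacetal is stable at −78 °C until work-up; the first equivalent of hydride is consumed by the C1 hydroxyl.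

Step 11
Reactants: 16 (1S,2R,5R,6R)-2,6-bis(3,4-dimethoxyphenyl)-3,7-dioxabicyclo[3.3.0]octane-1,4-diol
Product: 17 (+)-gmelinol, (1S,2R,5R,6R)-2,6-bis(3,4-dimethoxyphenyl)-3,7-dioxabicyclo[3.3.0]octan-1-ol
Conditions: Et3SiH, BF3·OEt2, CH2Cl2, −78 °C; aq. NaHCO3 added cold
Reagents that add atoms: none
Why: ionic hydrogenation of the lactol through the C4 oxocarbenium ion gives the methylene ether without creating a stereocentre, and the cold, short reaction with a basic quench should avoid acid-induced epimerisation of the benzylic ether carbons C2 and C6.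

**Compound list**

1 | (S)-glyceraldehyde acetonide, (S)-2,2-dimethyl-1,3-dioxolane-4-carbaldehyde | O=C[C@@H]1COC(C)(C)O1 | starting material
2 | 4-bromoveratrole (4-bromo-1,2-dimethoxybenzene) | COc1ccc(Br)cc1OC | starting material
3 | 3,4-dimethoxyphenylmagnesium bromide | COc1ccc([Mg]Br)cc1OC | intermediate
4 | (R)-(3,4-dimethoxyphenyl)[(S)-2,2-dimethyl-1,3-dioxolan-4-yl]methanol | COc1ccc(cc1OC)[C@@H](O)[C@@H]1COC(C)(C)O1 | intermediate
5 | (R)-(3,4-dimethoxyphenyl)[(S)-2,2-dimethyl-1,3-dioxolan-4-yl]methyl bromoacetate | COc1ccc(cc1OC)[C@@H](OC(=O)CBr)[C@@H]1COC(C)(C)O1 | intermediate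
6 | (R)-(3,4-dimethoxyphenyl)[(S)-2,2-dimethyl-1,3-dioxolan-4-yl]methyl diazoacetate | COc1ccc(cc1OC)[C@@H](OC(=O)C=[N+]=[N-])[C@@H]1COC(C)(C)O1 | intermediate
7 | (5S,6R)-6-(3,4-dimethoxyphenyl)-2,2-dimethyl-1,3,7-trioxaspiro[4.4]nonan-8-one | COc1ccc(cc1OC)[C@H]2OC(=O)C[C@@]23OC(C)(C)OC3 | intermediate
8 | (4S,5R)-5-(3,4-dimethoxyphenyl)-4-hydroxy-4-(hydroxymethyl)oxolan-2-one | COc1ccc(cc1OC)[C@H]2OC(=O)C[C@]2(O)CO | intermediate
9 | (4S,5R)-4-[(tert-butyldimethylsilyloxy)methyl]-5-(3,4-dimethoxyphenyl)-4-hydroxyoxolan-2-one | COc1ccc(cc1OC)[C@H]2OC(=O)C[C@]2(O)CO[Si](C)(C)C(C)(C)C | intermediate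
10 | methyl 3,4-dimethoxybenzoate | COc1ccc(cc1OC)C(=O)OC | starting material
11 | dilithium alkoxide-enolate of 9 | COc1ccc(cc1OC)[C@H]2OC(O[Li])=C[C@]2(O[Li])CO[Si](C)(C)C(C)(C)C | intermediate
12 | (3RS,4S,5R)-4-[(tert-butyldimethylsilyloxy)methyl]-3-(3,4-dimethoxybenzoyl)-5-(3,4-dimethoxyphenyl)-4-hydroxyoxolan-2-one | COc1ccc(cc1OC)[C@H]2OC(=O)C(C(=O)c3ccc(OC)c(OC)c3)[C@]2(O)CO[Si](C)(C)C(C)(C)C | intermediate
13 | (3RS,4S,5R)-3-(3,4-dimethoxybenzoyl)-5-(3,4-dimethoxyphenyl)-4-hydroxy-4-(hydroxymethyl)oxolan-2-one | COc1ccc(cc1OC)[C@H]2OC(=O)C(C(=O)c3ccc(OC)c(OC)c3)[C@]2(O)CO | intermediate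
14 | (1S,2R,5S)-2,6-bis(3,4-dimethoxyphenyl)-1,6-dihydroxy-3,7-dioxabicyclo[3.3.0]octan-4-one (C6 anomers) | COc1ccc(cc1OC)[C@H]2OC(=O)[C@@H]3C(O)(c4ccc(OC)c(OC)c4)OC[C@]23O | intermediate
15 | (1S,2R,5R,6R)-2,6-bis(3,4-dimethoxyphenyl)-1-hydroxy-3,7-dioxabicyclo[3.3.0]octan-4-one | COc1ccc(cc1OC)[C@H]2OC(=O)[C@@H]3[C@H](c4ccc(OC)c(OC)c4)OC[C@]23O | intermediate
16 | (1S,2R,5R,6R)-2,6-bis(3,4-dimethoxyphenyl)-3,7-dioxabicyclo[3.3.0]octane-1,4-diol (C4 anomers) | COc1ccc(cc1OC)[C@H]2OC(O)[C@@H]3[C@H](c4ccc(OC)c(OC)c4)OC[C@]23O | intermediate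
17 | (+)-gmelinol | COc1ccc([C@H]2OC[C@@H]3[C@H](c4ccc(OC)c(OC)c4)OC[C@]23O)cc1OC | target

**Step count**

Total: 11 steps. Longest linear sequence: 11 steps (1 to 17); 2 and 10 are purchased and enter in steps 1 and 7.

**Steps most likely to fail, with fallbacks**

1. Step 4 (carbene C–H insertion). The carbene may be diverted into oxonium ylide formation at a dioxolane oxygen, addition to the dimethoxyphenyl ring, insertion at the C8 methylene or dimerisation, so that little γ-lactone forms. The fallback sets out from 5 and returns at 9, bypassing 6, 7 and 8. It makes the C1–C5 bond by an intramolecular Reformatsky addition to a C1 ketone instead of by insertion into C1–H. Aqueous AcOH should remove the acetonide of 5 to give (1R,2S)-1-(3,4-dimethoxyphenyl)-2,3-dihydroxypropyl bromoacetate F1, kept cold and acidic to limit acyl migration. TBSOTf with 2,6-lutidine at −78 °C should silylate the primary hydroxyl to give (1R,2S)-3-(tert-butyldimethylsilyloxy)-1-(3,4-dimethoxyphenyl)-2-hydroxypropyl bromoacetate F2. Dess–Martin periodinane should oxidise the remaining secondary alcohol to (R)-3-(tert-butyldimethylsilyloxy)-1-(3,4-dimethoxyphenyl)-2-oxopropyl bromoacetate F3. Activated Zn in THF should then form the zinc enolate, which adds to the C1 ketone, closes ring A and gives 9 after aqueous NH4Cl. In this variant C1 is set by facial selectivity, not by retention. The wanted isomer has CH2OTBS trans to the C2 aryl group, but the selectivity is not secured, and the C1 epimer may have to be separated.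

2. Step 7 (dianion acylation). The hindered C5 enolate may be acylated too slowly by the electron-rich ester, and on warming the dianion may be lost through retro-aldol opening at C1 or proton transfer. The fallback sets out from 9 and returns at 12, and uses the more electrophilic aldehyde in place of the ester. The dianion 11, generated as in step 7 with 2.2 equiv of i-Pr2NLi, should add at −78 °C to 3,4-dimethoxybenzaldehyde to give the aldol adduct (4S,5R)-4-[(tert-butyldimethylsilyloxy)methyl]-3-[(3,4-dimethoxyphenyl)(hydroxy)methyl]-5-(3,4-dimethoxyphenyl)-4-hydroxyoxolan-2-one F4, as diastereomers at C5 and C6 that are both erased later. Dess–Martin periodinane buffered with NaHCO3 should oxidise only the secondary benzylic alcohol, the C1 alcohol being tertiary, to give 12.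

3. Step 1 (Grignard addition). Poor facial selectivity may leave much of the material as the syn C2 epimer. The fallback sets out from the mixture of 4 and its C2 epimer obtained in step 1 and returns at 4. Dess–Martin periodinane should convert both epimers into the single ketone (S)-(3,4-dimethoxyphenyl)(2,2-dimethyl-1,3-dioxolan-4-yl)methanone F5. Zn(BH4)2 in Et2O at −30 °C should reduce it through the five-membered zinc chelate between the carbonyl oxygen and the α dioxolane oxygen (Cram chelate control), with hydride arriving from the side of the C1 hydrogen, to give the anti alcohol 4.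

**Further compounds**

F1 | step 4 | (1R,2S)-1-(3,4-dimethoxyphenyl)-2,3-dihydroxypropyl bromoacetate | COc1ccc(cc1OC)[C@@H](OC(=O)CBr)[C@@H](O)CO
F2 | step 4 | (1R,2S)-3-(tert-butyldimethylsilyloxy)-1-(3,4-dimethoxyphenyl)-2-hydroxypropyl bromoacetate | COc1ccc(cc1OC)[C@@H](OC(=O)CBr)[C@@H](O)CO[Si](C)(C)C(C)(C)C
F3 | step 4 | (R)-3-(tert-butyldimethylsilyloxy)-1-(3,4-dimethoxyphenyl)-2-oxopropyl bromoacetate | COc1ccc(cc1OC)[C@@H](OC(=O)CBr)C(=O)CO[Si](C)(C)C(C)(C)C
F4 | step 7 | (4S,5R)-4-[(tert-butyldimethylsilyloxy)methyl]-3-[(3,4-dimethoxyphenyl)(hydroxy)methyl]-5-(3,4-dimethoxyphenyl)-4-hydroxyoxolan-2-one | COc1ccc(cc1OC)[C@H]2OC(=O)C(C(O)c3ccc(OC)c(OC)c3)[C@]2(O)CO[Si](C)(C)C(C)(C)C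
F5 | step 1 | (S)-(3,4-dimethoxyphenyl)(2,2-dimethyl-1,3-dioxolan-4-yl)methanone | COc1ccc(cc1OC)C(=O)[C@@H]1COC(C)(C)O1
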